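The data come from a simulation for an exercise, noise included.

The pitfall in a clean run is to take its last target reading as the yield of the recipe: Saturday's run stopped at 4.00 min with 92.7 % target, but the new flasks stand for 20 min.

| flask | substrate | free catalyst | temperature | remark | time |
|---|---|---|---|---|---|
| Saturday's | 0.63 M | 0.20 mM | 25 °C | run made earlier |  |
| theta | 0.63 M | 0.40 mM | 25 °C |  | 20 min |
| zeta | 0.63 M | 0.40 mM | 50 °C |  | 20 min |
| gamma | 0.63 M | 0.40 mM | 75 °C |  | 20 min |

Saturday's run (percent of the substrate charged)

| time / min | isomer of the product / % | target / % | substrate / % | catalyst intermediate / % |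
|---|---|---|---|---|
| 0.200 | 0.1 | 3.1 | 93.2 | 0 |
| 0.667 | 0 | 18.9 | 79.6 | 0.2 |
| 1.00 | 1.3 | 27.1 | 72.1 | 2.0 |
| 1.50 | 0.4 | 40.9 | 58.4 | 2.2 |
| 2.50 | 3.4 | 66.3 | 31.9 | 0 |
| 3.00 | 2.8 | 78.9 | 22.4 | 0 |
| 4.00 | 4.4 | 92.7 | 2.7 | 1.0 |

(readings scatter by 1 percentage point)

- the earlier runs do not show what temperature does; that part of a forecast is a guess
- no earlier run changes the charge of free catalyst; that part of a forecast is a guess

* which of these there is most of at the end, counted by the substrate in it, theta (isomer of the product / catalyst intermediate / substrate / target)
* which of these there is most of at the end, counted by the substrate in it, zeta (isomer of the product / catalyst intermediate / substrate / target)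
* which of these there is most of at the end, counted by the substrate in it, gamma (isomer of the product / catalyst intermediate / substrate / target)
* final amount of the leader among these, as a percentage of the substrate charged, in theta
* final amount of the leader among these, as a percentage of the substrate charged, in zeta
* final amount of the leader among these, as a percentage of the substrate charged, in gamma

Saturday's substrate falls on a nearly straight line, so the rate reads as zero order in c_substrate, and this reckoning takes its pace to go with the catalyst charge. No run varies that charge, so it is a guess that doubling it in theta halves the time. Substrate then lasts about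

t_out = 2.10 min

and the rest of the time is a hold. During the hold this reckoning follows c_target, and the bracket for theta comes from two ways of reading Saturday's last isomer value.

Ceiling: the isomer is a parallel route with a fixed share, and target keeps

c_target/(c_target + c_isomer) = 95.5 %

Floor: the isomer comes from target, first order, with no way back. Target averages about half its last value over Saturday's run, so

k_leak = 4.4 % / (46.4 % × 4.00 min) = 0.0237 min⁻¹

This is the leak constant, the isomer made per minute per unit of target present, and it is a reading with the scatter of 1 percentage point. Target in theta has, by this reckoning, a mean age of 19.0 min. The floor keeps the ceiling's share as well, which counts Saturday's isomer twice and errs low, so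

floor = ceiling × exp(−k_leak × age) = 60.9 %

At 1.50 min a fixed share predicts 1.94 % isomer, the leak 0.728 %, and the reading is 0.4 %. The two predictions lie 1.2 points apart against a scatter of 1 point, and this reckoning leans to the floor, weakly.

By this reckoning target leads in theta, where even the floor stands above half of the charge. At that age target falls below half of the charge once the leak is 1.44 times this reading. This reckoning guesses that heat takes the leak past that factor, and so guesses the isomer ahead in zeta and gamma.

The forecast differs, with target, target and target leading at 90 %, 85 % and 76 %, its theta value inside the bracket, and it says “The temperature effect is a guess”.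

Theta ends with target at 75.4 %, inside the bracket, zeta with isomer of the product at 61.1 %, gamma with isomer of the product at 55.8 %.

    target ⇌ isomer of the product (K = 1.90, k = 2.70 × 10⁻⁴ s⁻¹, Ea = 86.0 kJ mol⁻¹, ΔH = −6.00 kJ mol⁻¹)
    substrate + free catalyst → catalyst intermediate (k = 480 M⁻¹ s⁻¹, Ea = 47.0 kJ mol⁻¹)
    catalyst intermediate → free catalyst + target (k = 16.0 s⁻¹, Ea = 55.0 kJ mol⁻¹)
    free catalyst → spent catalyst (k = 0.00580 s⁻¹, Ea = 85.0 kJ mol⁻¹)
    (constants at 25 °C)

Theta holds 0 % substrate at 10.0 min, yet its target still goes from 86.8 % to 75.4 % by 20.0 min; the leak constant gives 68.5 % for that moment. The same flask as zeta, read at 5.0 min, holds 48.3 % target. Reaching that from the ceiling in that time takes, on average, 0.136 min⁻¹, which is 5.74 times the leak constant.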